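Ring A is disconnected at C3–C4 (labdane numbering): the gem-dimethyl carbon C4 next to the C3 carbinol is read as the Markovnikov hydrogen-atom adduct of an isopropenyl group, and C3–O as an aldehyde. This maps ring B with C5 and C10 onto (R)-carvone, whose isopropenyl group becomes C4, C18 and C19. One hydrogen-atom-transfer radical cyclisation of an isopropenyl aldehyde closes ring A, creates the quaternary C4 and sets the C3 carbinol. The precursor is carvone carrying a methyl and a 3-oxopropyl arm on C6 (future C10). The C9 carbinol is then set by α-face epoxidation of a C9 methylene, and the butenolide is joined by a B-alkyl Suzuki coupling.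

Key step: step 4

Remark: bicyclic compounds are numbered as labdanes (ring A = C1–C5 and C10; ring B = C5–C10; C18/C19 on C4, C17 on C8, C20 on C10, side chain C11–C16 on C9; C20 is β).

Step 1
Reactants: 1 (R)-(−)-carvone
Product: 3 (5R,6S)-2,6-dimethyl-5-(prop-1-en-2-yl)cyclohex-2-en-1-one (trans-6-methylcarvone; the minor 6R epimer is carried along), via lithium dienolate of carvone 2 (not isolated)
Conditions: LiN(iPr)2, THF, −78 °C; then MeI, −78 to 0 °C
Reagents that add atoms: methyl iodide, CI; lithium diisopropylamide, CC(C)N([Li])C(C)C (lithium only in intermediate 2)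
Why: Kinetic α′-deprotonation of the enone and C-methylation of the cross-conjugated dienolate (enolate alkylation); the configuration of the new C6 centre is irrelevant because it is planarised again in step 2.

Step 2
Reactants: 3 trans-6-methylcarvone; 4 propargyl bromide
Product: 6 (5S,6S)-2,6-dimethyl-5-(prop-1-en-2-yl)-6-(prop-2-yn-1-yl)cyclohex-2-en-1-one (propargyl trans and methyl cis to the isopropenyl group), via lithium dienolate of 6-methylcarvone 5 (not isolated)
Conditions: LiN(iPr)2, THF, −78 °C; then 4, DMPU, −78 to −20 °C
Reagents that add atoms: lithium diisopropylamide, CC(C)N([Li])C(C)C (lithium only in intermediate 5)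
Why: Enolate alkylation that builds the quaternary carbon (future C10); the isopropenyl group on the neighbouring carbon sits pseudoaxial in the enolate to avoid allylic strain with the enolate methyl, so the electrophile should enter anti to it and the propargyl arm ends up trans.

Step 3
Reactants: 6 methyl propargyl carvone
Product: 7 3-[(1S,6S)-1,3-dimethyl-2-oxo-6-(prop-1-en-2-yl)cyclohex-3-en-1-yl]propanal
Conditions: CpRu(MeCN)3PF6 (5 mol %), 5,5′-bis(trifluoromethyl)-2,2′-bipyridine (5 mol %), NMP/H2O 4:1, 25 °C
Reagents that add atoms: water, O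
Why: Ruthenium-catalysed anti-Markovnikov hydration of the terminal alkyne through a ruthenium vinylidene should give the aldehyde and leave the enone and the 1,1-disubstituted alkene untouched; no stereocentre is formed.

Step 4
Reactants: 7 isopropenyl enone aldehyde
Product: 8 3β-hydroxy-11,12,13,14,15,16-hexanorlabd-7-en-9-one (trans-fused; 5α-H, 10β-CH3, C4 gem-dimethyl, C7=C8 enone)
Conditions: Fe(acac)3 (30 mol %), PhSiH3 (slow addition), EtOH, 60 °C, Ar
Reagents that add atoms: none
Why: A trivalent iron hydride made from Fe(acac)3, PhSiH3 and EtOH transfers a hydrogen atom to the CH2 terminus of the isopropenyl group, the tertiary C4 radical adds to the aldehyde carbon C3, and the resulting alkoxy radical is reduced by divalent iron and protonated by ethanol. The closest known reaction type is the MHAT-initiated reductive radical cyclisation of alkene-tethered ketones under the same iron–silane conditions, here applied to an aldehyde acceptor. Ring A closes in the 6-exo-trig mode (attack on the carbonyl carbon, oxygen exocyclic), and the trans ring fusion is not at stake because C5 and C10 already carry the radical carbon and the propanal arm trans-diequatorial. The new stereocentre C3 is controlled by the chair-like transition state in which the C=O oxygen is pseudoequatorial, clear of the axial hydrogens at C1 and C5, and since the addition is reversible by β-scission, the more stable equatorial 3β-alkoxy radical should be the one that is reduced; C4 becomes quaternary without being stereogenic. The step needs hydrogen-atom transfer to the electron-rich 1,1-disubstituted alkene and not to the conjugated enone, which the low reactivity of this hydride towards electron-poor alkenes should secure (carvone is functionalised at its isopropenyl group under related Mukaiyama-type conditions). It also needs cyclisation to outrun reduction of the C4 radical and hydrosilylation of the aldehyde, which the short tether, the slow silane addition and the impossibility of a competing closure onto C9 (a four-membered ring) should secure.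

Step 5
Reactants: 8 bicyclic hydroxy enone
Product: 10 3β-hydroxy-11,12,13,14,15,16-hexanor-8βH-labdan-9-one (8α-methyl, equatorial), via 8αH epimer of the ketone 9 (not isolated)
Conditions: H2 (1 atm), Pd/C, EtOAc, rt; filter; then NaOMe, MeOH, rt
Reagents that add atoms: none
Why: Catalytic hydrogenation of the only remaining C=C, expected from the open α-face, followed by base equilibration α to the C9 ketone; in the rigid trans-decalin an axial 8β-methyl clashes syn-diaxially with C20, so thermodynamic control should set C8 as the equatorial 8α-methyl epimer.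

Step 6
Reactants: 10 hydroxy ketone
Product: 11 12,13,14,15,16-pentanor-8βH-labd-9(11)-en-3β-ol (exocyclic methylene on C9)
Conditions: Ph3PCH3Br, KOtBu (both in excess), toluene, 90 °C
Reagents that add atoms: methyltriphenylphosphonium bromide, C[P+](c1ccccc1)(c1ccccc1)c1ccccc1.[Br-]
Why: Wittig methylenation at elevated temperature is established for hindered 2,2,6-trisubstituted cyclohexanones; the free 3-OH is carried as its alkoxide and C8 stays at its thermodynamic configuration under the basic conditions.

Step 7
Reactants: 11 exocyclic alkene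
Product: 12 9α,11-epoxy-12,13,14,15,16-pentanor-8βH-labdan-3β-ol (spiro-epoxide, oxygen α and axial, C11 β and equatorial)
Conditions: mCPBA, NaHCO3, CH2Cl2, 0 °C
Reagents that add atoms: 3-chloroperbenzoic acid, O=C(OO)c1cccc(Cl)c1
Why: Prilezhaev epoxidation; the axial C20 methyl on the neighbouring carbon covers the β-face of the C9=C11 bond, so the peracid should attack from the α-face and set C9 with the oxygen α.

Step 8
Reactants: 12 spiro-epoxide
Product: 13 13,14,15,16-tetranor-8βH-labd-11-ene-3β,9α-diol (9β-vinyl, 9α-OH)
Conditions: Me3S+ I−, n-BuLi (both in excess), THF, −10 °C to rt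
Reagents that add atoms: trimethylsulfonium iodide, C[S+](C)C.[I-]
Why: One-carbon homologation of an epoxide to an allylic alcohol with dimethylsulfonium methylide (SN2 opening at the primary C11, then ylide-mediated elimination of dimethyl sulfide from the γ-alkoxy sulfonium salt); the C9–O bond is not touched, so the 9α-oxygen is kept.

Step 9
Reactants: 13 vinyl diol
Product: 14 3β-acetoxy-13,14,15,16-tetranor-8βH-labd-11-en-9α-ol
Conditions: Ac2O, pyridine, DMAP (cat.), CH2Cl2, rt
Reagents that add atoms: acetic anhydride, CC(=O)OC(C)=O
Why: DMAP-catalysed acylation should acetylate the equatorial secondary 3-OH only, because the tertiary 9-OH between C8 and the quaternary C10 is too hindered to react.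

Step 10
Reactants: 14 acetoxy vinyl carbinol; 15 3-bromofuran-2(5H)-one
Product: 17 3β-acetoxy-9α-hydroxy-8βH-labd-13-en-16,15-olide (target CNP0117645.1), via B-alkyl-9-BBN borane 16 (not isolated)
Conditions: 9-BBN (excess), THF, 60 °C; then 15, PdCl2(dppf) (5 mol %), AsPh3, aq. K3PO4, DMF, rt
Reagents that add atoms: 9-borabicyclo[3.3.1]nonane, B1C2CCCC1CCC2 (its atoms stay only in intermediate 16)
Why: Anti-Markovnikov hydroboration of the vinyl group and B-alkyl Suzuki–Miyaura coupling with the α-bromobutenolide should form C12–C13 with the butenolide double bond already in place, under a base mild enough for the acetate and the lactone; no stereocentre is touched.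

Compound list
1 | (R)-(−)-carvone, (5R)-2-methyl-5-(prop-1-en-2-yl)cyclohex-2-en-1-one | CC1=CC[C@H](CC1=O)C(=C)C | starting material
2 | lithium dienolate of carvone (O–Li on C1, C1=C6 and C2=C3) | [Li]OC1=C[C@H](C(C)=C)CC=C1C | intermediate (not isolated)
3 | (5R,6S)-2,6-dimethyl-5-(prop-1-en-2-yl)cyclohex-2-en-1-one (trans-6-methylcarvone, major epimer) | C[C@H]1[C@@H](CC=C(C)C1=O)C(C)=C | intermediate
4 | propargyl bromide (3-bromoprop-1-yne) | C#CCBr | starting material
5 | lithium dienolate of 6-methylcarvone | [Li]OC1=C(C)[C@H](C(C)=C)CC=C1C | intermediate (not isolated)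
6 | (5S,6S)-2,6-dimethyl-5-(prop-1-en-2-yl)-6-(prop-2-yn-1-yl)cyclohex-2-en-1-one | C#CC[C@@]1(C)[C@@H](CC=C(C)C1=O)C(C)=C | intermediate
7 | 3-[(1S,6S)-1,3-dimethyl-2-oxo-6-(prop-1-en-2-yl)cyclohex-3-en-1-yl]propanal | O=CCC[C@@]1(C)[C@@H](CC=C(C)C1=O)C(C)=C | intermediate
8 | 3β-hydroxy-11,12,13,14,15,16-hexanorlabd-7-en-9-one | O[C@H]1CC[C@@]2(C)[C@@H](CC=C(C)C2=O)C1(C)C | intermediate
9 | 3β-hydroxy-11,12,13,14,15,16-hexanor-8αH-labdan-9-one (8β-methyl epimer) | O[C@H]1CC[C@@]2(C)[C@@H](CC[C@H](C)C2=O)C1(C)C | intermediate (not isolated)
10 | 3β-hydroxy-11,12,13,14,15,16-hexanor-8βH-labdan-9-one (8α-methyl) | O[C@H]1CC[C@@]2(C)[C@@H](CC[C@@H](C)C2=O)C1(C)C | intermediate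
11 | 12,13,14,15,16-pentanor-8βH-labd-9(11)-en-3β-ol | O[C@H]1CC[C@@]2(C)[C@@H](CC[C@@H](C)C2=C)C1(C)C | intermediate
12 | 9α,11-epoxy-12,13,14,15,16-pentanor-8βH-labdan-3β-ol | O[C@H]1CC[C@@]2(C)[C@@H](CC[C@@H](C)[C@]2(O3)C3)C1(C)C | intermediate
13 | 13,14,15,16-tetranor-8βH-labd-11-ene-3β,9α-diol | O[C@H]1CC[C@@]2(C)[C@@H](CC[C@@H](C)[C@]2(O)C=C)C1(C)C | intermediate
14 | 3β-acetoxy-13,14,15,16-tetranor-8βH-labd-11-en-9α-ol | CC(=O)O[C@H]1CC[C@@]2(C)[C@@H](CC[C@@H](C)[C@]2(O)C=C)C1(C)C | intermediate
15 | 3-bromofuran-2(5H)-one (α-bromobutenolide) | O=C1OCC=C1Br | starting material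
16 | 3β-acetoxy-12-(9-borabicyclo[3.3.1]nonan-9-yl)-13,14,15,16-tetranor-8βH-labdan-9α-ol | CC(=O)O[C@H]1CC[C@@]2(C)[C@@H](CC[C@@H](C)[C@]2(O)CCB2C3CCCC2CCC3)C1(C)C | intermediate (not isolated)
17 | 3β-acetoxy-9α-hydroxy-8βH-labd-13-en-16,15-olide (CNP0117645.1) | CC(=O)O[C@H]1CC[C@@]2(C)[C@@H](CC[C@@H](C)[C@]2(O)CCC2=CCOC2=O)C1(C)C | target

Total step count: 10 steps. Longest linear sequence: 10 steps, from (R)-carvone 1.

Steps most likely to fail

Step 4. The ring closure is reversible, so reduction of the C4 radical to an isopropyl group may outrun it, and the facial selectivity at C3 may be poor. The fallback sets out from 7 and comes back at 8. The aldehyde of 7 is converted with I2 in aqueous NH3/THF into 3-[(1S,6S)-1,3-dimethyl-2-oxo-6-(prop-1-en-2-yl)cyclohex-3-en-1-yl]propanenitrile F1. The same iron hydride conditions then close ring A by addition of the C4 radical to the nitrile carbon, a known HAT-initiated alkene–nitrile cyclisation whose iminyl radical fragments back less readily. Hydrolysis of the imine on acidic work-up gives 11,12,13,14,15,16-hexanorlabd-7-ene-3,9-dione F2. NaBH4 in MeOH at −20 °C should reduce the saturated C3 ketone in preference to the hindered conjugated C9 ketone, with axial hydride delivery from the α-face giving the equatorial 3β-alcohol 8, so that C3 is set by the reagent and not in the radical step.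

Step 8. Substitution at the neopentyl-like C11 may be slow, and the strongly basic ylide may isomerise the epoxide instead. The fallback sets out from 11 and comes back at 13. Upjohn dihydroxylation of 11 (OsO4 cat., NMO, acetone/H2O), from the same open α-face, should give 12,13,14,15,16-pentanor-8βH-labdane-3β,9α,11-triol F3. Selective oxidation of the primary hydroxyl (TEMPO, PhI(OAc)2, CH2Cl2) gives 3β,9α-dihydroxy-12,13,14,15,16-pentanor-8βH-labdan-11-al F4. Wittig methylenation with excess Ph3P=CH2 in THF at 0 °C then gives 13.

Step 10. The aqueous base may open or isomerise the bromobutenolide, and the hindered alkylborane may lose boron by protonolysis before it transmetalates. The fallback sets out from 14 and comes back at 17. Hydroboration–oxidation (9-BBN, THF; then NaBO3·4H2O) gives 3β-acetoxy-13,14,15,16-tetranor-8βH-labdane-9α,12-diol F5. Appel iodination of the primary alcohol (I2, PPh3, imidazole, CH2Cl2) gives 3β-acetoxy-12-iodo-13,14,15,16-tetranor-8βH-labdan-9α-ol F6. A base-free nickel-catalysed reductive cross-electrophile coupling of F6 with 15 (NiCl2(dme), 4,4′-di-tert-butyl-2,2′-bipyridine, Zn, DMA, rt) then gives 17.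

Further compounds
F1 | step 4 | 3-[(1S,6S)-1,3-dimethyl-2-oxo-6-(prop-1-en-2-yl)cyclohex-3-en-1-yl]propanenitrile | N#CCC[C@@]1(C)[C@@H](CC=C(C)C1=O)C(C)=C
F2 | step 4 | 11,12,13,14,15,16-hexanorlabd-7-ene-3,9-dione | O=C1CC[C@@]2(C)[C@@H](CC=C(C)C2=O)C1(C)C
F3 | step 8 | 12,13,14,15,16-pentanor-8βH-labdane-3β,9α,11-triol | O[C@H]1CC[C@@]2(C)[C@@H](CC[C@@H](C)[C@]2(O)CO)C1(C)C
F4 | step 8 | 3β,9α-dihydroxy-12,13,14,15,16-pentanor-8βH-labdan-11-al | O[C@H]1CC[C@@]2(C)[C@@H](CC[C@@H](C)[C@]2(O)C=O)C1(C)C
F5 | step 10 | 3β-acetoxy-13,14,15,16-tetranor-8βH-labdane-9α,12-diol | CC(=O)O[C@H]1CC[C@@]2(C)[C@@H](CC[C@@H](C)[C@]2(O)CCO)C1(C)C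
F6 | step 10 | 3β-acetoxy-12-iodo-13,14,15,16-tetranor-8βH-labdan-9α-ol | CC(=O)O[C@H]1CC[C@@]2(C)[C@@H](CC[C@@H](C)[C@]2(O)CCI)C1(C)C
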